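**Retrosynthetic overview**

1. The target is a trimer of epicatechin 3-O-gallate (U and M) and catechin (L). The last operations are hydrogenolysis of eighteen benzyl ethers and, before it, formation of C4(M)–C8(L) by TMSOTf ionisation of a C4 methyl ether of M in the presence of tetra-O-benzylcatechin.
2. Feature: in unit M, O1 is the phenol oxygen para to C6 (the carbon bonded to C4 of U), and it is bonded to the benzylic C2, whose aryl group (ring B) is cis to the C3 oxygen. The O1–C2 bond of ring C of M is therefore made by that phenol oxygen opening a (2S,3S)-cis-epoxide at C2 with inversion; the epoxide oxygen becomes the 3-hydroxyl that is galloylated.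
3. The cis-epoxide comes from Jacobsen epoxidation of a (Z)-alkene. The alkene is built on ring D by phenol-directed ortho-formylation, acetylide addition, O-methylation (the later C4 leaving group) and semihydrogenation.
4. The C4(U)–C6(M) bond is made first: the C4 cation of benzylated epicatechin gallate is arylated by a 3,5-bis(benzyloxy)phenyl silyl ether para to the silyloxy group, so the 4→6 link is fixed before ring C of M exists.
5. Ring order: rings A, B, C of U and of L are bought with epicatechin and catechin; ring D (later ring A of M) and ring B of M are bought as arenes; ring C of M is the only ring formed (step 16).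

Key step: step 16

**Remarks on the chemistry**

- Flavan numbering is used for the three-carbon chain of unit M before ring closure (C4 carbinol carbon, C3, benzylic C2). Ring D is the phloroglucinol-type ring that becomes ring A of unit M. Bn = benzyl, TIPS = triisopropylsilyl, Gal(Bn)3 = 3,4,5-tris(benzyloxy)benzoyl.
- Assumption: the acetylide addition of step 11 is not stereoselective at the new carbinol carbon (C4 of unit M). This centre is erased by ionisation in step 19, so both epimers are carried together. Names and SMILES of 17–23 show the epimer that ends as the 4β-methyl ether; its C4 epimer accompanies it.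

**Route**

Step 1
Reactants: 1 (−)-epicatechin
Product: 2 5,7,3',4'-tetra-O-benzyl-(−)-epicatechin
Conditions: BnBr (4.4 equiv), K2CO3, DMF, 0 °C to rt
Reagents that add atoms: benzyl bromide BrCc1ccccc1
Why: Williamson etherification of the four phenols, which are far more acidic than the C3 alcohol, leaves the secondary hydroxyl free and does not touch C2 or C3.

Step 2
Reactants: 2 5,7,3',4'-tetra-O-benzyl-(−)-epicatechin
Product: 3 4β-(2-ethoxyethoxy)-5,7,3',4'-tetra-O-benzylepicatechin (3,4-trans)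
Conditions: DDQ (2 equiv), 2-ethoxyethanol (5 equiv), CH2Cl2, rt
Reagents that add atoms: 2-ethoxyethanol CCOCCO
Why: DDQ benzylic oxidation removes hydride from C4 of the electron-rich ring A, and the alcohol traps the cation from the β face, anti to the C2 aryl group and the C3 hydroxyl, which sets C4.

Step 3
Reactants: 4 3,4,5-tris(benzyloxy)benzoic acid
Product: 5 3,4,5-tris(benzyloxy)benzoyl chloride
Conditions: (COCl)2 (1.5 equiv), DMF (cat.), CH2Cl2, 0 °C to rt; volatiles removed, used crude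
Reagents that add atoms: oxalyl chloride O=C(Cl)C(=O)Cl
Why: Acyl chloride formation with oxalyl chloride under DMF catalysis (chloroiminium activation) converts the carboxylic acid into the acid chloride with loss of only gaseous by-products, and the aryl benzyl ethers are inert to it.

Step 4
Reactants: 3 4β-(2-ethoxyethoxy)-5,7,3',4'-tetra-O-benzylepicatechin; 5 3,4,5-tris(benzyloxy)benzoyl chloride
Product: 6 3-O-Gal(Bn)3-4β-(2-ethoxyethoxy)-5,7,3',4'-tetra-O-benzylepicatechin
Conditions: 5 (1.5 equiv), Et3N (3 equiv), DMAP (0.2 equiv), CH2Cl2, 0 °C to rt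
Reagents that add atoms: none
Why: DMAP-catalysed acylation of the axial C3 hydroxyl by the acid chloride proceeds with retention, and the ester then serves as protecting group and as the participating group for the arylation at C4.

Step 5
Reactants: 7 3,5-bis(benzyloxy)phenol
Product: 8 [3,5-bis(benzyloxy)phenoxy]triisopropylsilane
Conditions: TIPSCl, imidazole, DMF, rt
Reagents that add atoms: triisopropylsilyl chloride CC(C)[Si](Cl)(C(C)C)C(C)C
Why: Silylation of the single phenol gives a ring D nucleophile whose three oxygens are already differentiated and whose bulky silyloxy group shields both of its ortho carbons.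

Step 6
Reactants: 6 3-O-Gal(Bn)3-4β-(2-ethoxyethoxy)-5,7,3',4'-tetra-O-benzylepicatechin; 8 [3,5-bis(benzyloxy)phenoxy]triisopropylsilane
Product: 9 4β-[2,6-bis(benzyloxy)-4-(triisopropylsilyloxy)phenyl]-3-O-Gal(Bn)3-5,7,3',4'-tetra-O-benzylepicatechin
Conditions: 8 (3 equiv), TMSOTf (0.5 equiv), CH2Cl2, −78 °C; Et3N quench
Reagents that add atoms: none
Why: Lewis acid ionisation of the C4 ether and Friedel–Crafts type arylation of the flavan-4-yl cation: the C3 ester bridges the α face so the arene enters from the β face (3,4-trans), and attack is expected at the carbon para to the hindered silyloxy group, between the two benzyloxy groups.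

Step 7
Reactants: 9 4β-[2,6-bis(benzyloxy)-4-(triisopropylsilyloxy)phenyl]-3-O-Gal(Bn)3-5,7,3',4'-tetra-O-benzylepicatechin
Product: 10 4β-[2,6-bis(benzyloxy)-4-hydroxyphenyl]-3-O-Gal(Bn)3-5,7,3',4'-tetra-O-benzylepicatechin
Conditions: Bu4NF (1.1 equiv), AcOH (1.1 equiv), THF, 0 °C
Reagents that add atoms: none
Why: Fluoride cleaves the aryl silyl ether, and the acetic acid buffer keeps the gallate ester and the benzyl ethers untouched, freeing the one phenol that lies para to the bond to unit U.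

Step 8
Reactants: 10 4β-[2,6-bis(benzyloxy)-4-hydroxyphenyl]-3-O-Gal(Bn)3-5,7,3',4'-tetra-O-benzylepicatechin
Product: 12 4β-[2,6-bis(benzyloxy)-3-formyl-4-hydroxyphenyl]-3-O-Gal(Bn)3-5,7,3',4'-tetra-O-benzylepicatechin, via salicyl alcohol 11 (not isolated)
Conditions: MgCl2 (3 equiv), Et3N (6 equiv), (CH2O)n (10 equiv), THF, reflux
Reagents that add atoms: paraformaldehyde (reacts as formaldehyde) C=O
Why: Casnati–Skattebøl ortho-formylation delivers formaldehyde through the magnesium phenoxide only to a carbon ortho to a free phenol and oxidises the hydroxymethyl intermediate with a second formaldehyde; the two ortho carbons of ring D are equivalent and rings A and B of unit U carry no free phenol.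

Step 9
Reactants: 12 4β-[2,6-bis(benzyloxy)-3-formyl-4-hydroxyphenyl]-3-O-Gal(Bn)3-5,7,3',4'-tetra-O-benzylepicatechin
Product: 13 4β-[2,6-bis(benzyloxy)-3-formyl-4-(triisopropylsilyloxy)phenyl]-3-O-Gal(Bn)3-5,7,3',4'-tetra-O-benzylepicatechin
Conditions: TIPSOTf, 2,6-lutidine, CH2Cl2, 0 °C
Reagents that add atoms: triisopropylsilyl triflate CC(C)[Si](OS(=O)(=O)C(F)(F)F)(C(C)C)C(C)C
Why: Silylation of the hydrogen-bonded phenol with the silyl triflate masks the nucleophile of the key step until the epoxide is in place, and the triisopropylsilyl group is slow to migrate to a neighbouring alkoxide.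

Step 10
Reactants: 14 3,4-bis(benzyloxy)benzaldehyde
Product: 15 1,2-bis(benzyloxy)-4-ethynylbenzene
Conditions: dimethyl (1-diazo-2-oxopropyl)phosphonate, K2CO3, MeOH/THF, rt
Reagents that add atoms: Ohira–Bestmann reagent COP(=O)(OC)C(=[N+]=[N-])C(C)=O
Why: Seyferth–Gilbert homologation in the Ohira–Bestmann variant converts the aryl aldehyde into the terminal alkyne under mild base that leaves the benzyl ethers alone.

Step 11
Reactants: 13 4β-[2,6-bis(benzyloxy)-3-formyl-4-(triisopropylsilyloxy)phenyl]-3-O-Gal(Bn)3-5,7,3',4'-tetra-O-benzylepicatechin; 15 1,2-bis(benzyloxy)-4-ethynylbenzene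
Product: 17 propargylic alcohol 4β-{2,6-bis(benzyloxy)-3-[(1R)-3-(3,4-bis(benzyloxy)phenyl)-1-hydroxyprop-2-yn-1-yl]-4-(triisopropylsilyloxy)phenyl}-3-O-Gal(Bn)3-5,7,3',4'-tetra-O-benzylepicatechin, via lithium acetylide 16 (not isolated)
Conditions: 15 (1.5 equiv), n-BuLi (1.4 equiv), THF, −78 °C; then 13, −78 to −40 °C; AcOH, −78 °C
Reagents that add atoms: none
Why: Acetylide 1,2-addition to the aldehyde is much faster at low temperature than attack on the hindered gallate ester, the cold acidic quench forestalls silyl migration from the phenol oxygen, and the carbinol centre forms without control (both epimers, the 1R one drawn).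

Step 12
Reactants: 17 propargylic alcohol
Product: 18 propargylic methyl ether 4β-{2,6-bis(benzyloxy)-3-[(1R)-3-(3,4-bis(benzyloxy)phenyl)-1-methoxyprop-2-yn-1-yl]-4-(triisopropylsilyloxy)phenyl}-3-O-Gal(Bn)3-5,7,3',4'-tetra-O-benzylepicatechin
Conditions: Me3OBF4, 1,8-bis(dimethylamino)naphthalene, 4 Å MS, CH2Cl2, 0 °C to rt
Reagents that add atoms: trimethyloxonium tetrafluoroborate C[O+](C)C.F[B-](F)(F)F
Why: O-methylation with Meerwein salt and a non-nucleophilic proton scavenger needs no alkoxide, so neither silyl migration nor acyl transfer can occur, and it installs the leaving group for step 19.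

Step 13
Reactants: 18 propargylic methyl ether
Product: 19 (Z)-alkene 4β-{2,6-bis(benzyloxy)-3-[(1R,2Z)-3-(3,4-bis(benzyloxy)phenyl)-1-methoxyprop-2-en-1-yl]-4-(triisopropylsilyloxy)phenyl}-3-O-Gal(Bn)3-5,7,3',4'-tetra-O-benzylepicatechin
Conditions: H2 (1 atm), Pd/CaCO3 poisoned with Pb(OAc)2, quinoline, EtOAc, rt, stopped after one equivalent of H2
Reagents that add atoms: none
Why: Lindlar semihydrogenation adds hydrogen syn to the alkyne and so fixes the (Z) geometry, which an alkenyl-metal addition of a (Z)-styryl halide would not keep, while benzyl ethers, esters and the silyl ether are inert to the poisoned catalyst.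

Step 14
Reactants: 19 (Z)-alkene
Product: 20 cis-epoxide 4β-{2,6-bis(benzyloxy)-3-[(S)-[(2S,3S)-3-(3,4-bis(benzyloxy)phenyl)oxiran-2-yl](methoxy)methyl]-4-(triisopropylsilyloxy)phenyl}-3-O-Gal(Bn)3-5,7,3',4'-tetra-O-benzylepicatechin
Conditions: (S,S)-(salen)MnCl, namely [(S,S)-N,N'-bis(3,5-di-tert-butylsalicylidene)cyclohexane-1,2-diaminato]manganese chloride with trivalent manganese (10 mol %), mCPBA (2 equiv), N-methylmorpholine N-oxide (5 equiv), CH2Cl2, −78 °C; chromatography on Et3N-deactivated silica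
Reagents that add atoms: mCPBA O=C(OO)c1cccc(Cl)c1
Why: Jacobsen–Katsuki epoxidation: the oxo-manganese species of the (S,S)-catalyst transfers oxygen to cis-disubstituted aryl alkenes on the face that makes the benzylic carbon S, as with indene and cis-β-methylstyrene, giving the (2S,3S)-cis-epoxide, and for the drawn C4 epimer this is also the face anti to ring D in the conformer of least 1,3-allylic strain; wrong-face and trans epoxides are diastereomers and are removed by chromatography.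

Step 15
Reactants: 20 cis-epoxide (silyl ether)
Product: 21 phenol cis-epoxide 4β-{2,6-bis(benzyloxy)-3-[(S)-[(2S,3S)-3-(3,4-bis(benzyloxy)phenyl)oxiran-2-yl](methoxy)methyl]-4-hydroxyphenyl}-3-O-Gal(Bn)3-5,7,3',4'-tetra-O-benzylepicatechin
Conditions: Bu4NF (1.1 equiv), AcOH (1.1 equiv), THF, 0 °C; crude phenol used at once
Reagents that add atoms: none
Why: Buffered fluoride desilylation frees the phenol para to unit U without leaving a phenoxide that could open the epoxide at C3 under basic conditions.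

Step 16
Reactants: 21 phenol cis-epoxide
Product: 22 benzylated epicatechin 3-O-gallate-(4β→6)-4β-methoxyepicatechin with free 3-hydroxyl on unit M
Conditions: CSA (0.1 equiv), CH2Cl2, −40 to −20 °C; Et3N quench
Reagents that add atoms: none
Why: The sulfonic acid protonates the epoxide and lengthens its benzylic C2–O bond, which the para benzyloxy group of ring B polarises, and the ortho phenol oxygen of ring D attacks C2 anti to the departing oxygen; this is the intramolecular acid-catalysed phenol opening of aryl epoxides used to make flavan-3-ols from 1,3-diarylpropene oxides. Ring C of unit M closes in the 6-endo mode (O1–C2) through a chair-like transition state with ring B pseudo-axial, while the 5-exo attack at C3 is disfavoured because C3 has no cation-stabilising group. The one new stereocentre, C2, is set by inversion of the epoxide carbon (2S to 2R), C3 keeps the configuration given in step 14 and its oxygen becomes the free 3-hydroxyl, so the 2,3-cis pattern follows from the cis geometry of the epoxide. The step needs concerted inversion to be faster than full ionisation to the benzylic cation, which would drift to the 2,3-trans ring, and faster than ionisation of the C4 methyl ether; the short tether that holds the phenol next to C2, a catalytic amount of a weak acid, a non-polar solvent and low temperature are what secure this. The site of closure is not in question because the only free phenol is the one para to the bond to unit U.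

Step 17
Reactants: 22 dimer with free 3-hydroxyl on unit M; 5 3,4,5-tris(benzyloxy)benzoyl chloride
Product: 23 benzylated epicatechin 3-O-gallate-(4β→6)-4β-methoxyepicatechin 3-O-gallate
Conditions: 5 (2 equiv), Et3N (4 equiv), DMAP (0.5 equiv), CH2Cl2, rt
Reagents that add atoms: none
Why: DMAP-catalysed acylation of the axial C3 hydroxyl of unit M by the acid chloride proceeds with retention under basic conditions that leave the acid-labile C4 methyl ether in place.

Step 18
Reactants: 24 (+)-catechin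
Product: 25 5,7,3',4'-tetra-O-benzyl-(+)-catechin
Conditions: BnBr (4.4 equiv), K2CO3, DMF, 0 °C to rt
Reagents that add atoms: benzyl bromide BrCc1ccccc1
Why: Williamson etherification of the four phenols leaves the C3 alcohol free and C8 as the most nucleophilic ring carbon.

Step 19
Reactants: 23 dimer bis-gallate C4 methyl ether; 25 5,7,3',4'-tetra-O-benzyl-(+)-catechin
Product: 26 octadeca-O-benzyl derivative of the target
Conditions: 25 (4 equiv), TMSOTf (0.5 equiv), CH2Cl2, −78 to −40 °C; Et3N quench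
Reagents that add atoms: none
Why: TMSOTf ionises the C4 methyl ether of unit M (either epimer gives the same cation), the C3 gallate bridges the α face, and C8 of the benzylated catechin adds from the β face in a Friedel–Crafts type flavan-4-yl arylation that sets C4 of M as 3,4-trans.

Step 20
Reactants: 26 octadeca-O-benzyl trimer
Product: 27 CNP0112921.1
Conditions: H2 (1 atm), Pd(OH)2/C, THF/MeOH/H2O, rt; filtration, lyophilisation
Reagents that add atoms: none
Why: Hydrogenolysis cleaves all eighteen benzyl ethers under neutral conditions in which the gallate esters, the interflavan bonds and the ring C ethers are stable.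

**Compound list**

1 | (−)-epicatechin | O[C@@H]1Cc2c(O)cc(O)cc2O[C@@H]1c1ccc(O)c(O)c1 | starting material
2 | 5,7,3',4'-tetra-O-benzyl-(−)-epicatechin | O[C@@H]1Cc2c(OCc9ccccc9)cc(OCc9ccccc9)cc2O[C@@H]1c1ccc(OCc9ccccc9)c(OCc9ccccc9)c1 | intermediate
3 | 4β-(2-ethoxyethoxy)-5,7,3',4'-tetra-O-benzylepicatechin (3,4-trans) | O[C@@H]1[C@@H](OCCOCC)c2c(OCc9ccccc9)cc(OCc9ccccc9)cc2O[C@@H]1c1ccc(OCc9ccccc9)c(OCc9ccccc9)c1 | intermediate
4 | 3,4,5-tris(benzyloxy)benzoic acid | O=C(O)c1cc(OCc2ccccc2)c(OCc2ccccc2)c(OCc2ccccc2)c1 | starting material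
5 | 3,4,5-tris(benzyloxy)benzoyl chloride | O=C(Cl)c1cc(OCc2ccccc2)c(OCc2ccccc2)c(OCc2ccccc2)c1 | intermediate
6 | 3-O-Gal(Bn)3-4β-(2-ethoxyethoxy)-5,7,3',4'-tetra-O-benzylepicatechin | O=C(c5cc(OCc9ccccc9)c(OCc9ccccc9)c(OCc9ccccc9)c5)O[C@@H]1[C@@H](OCCOCC)c2c(OCc9ccccc9)cc(OCc9ccccc9)cc2O[C@@H]1c1ccc(OCc9ccccc9)c(OCc9ccccc9)c1 | intermediate
7 | 3,5-bis(benzyloxy)phenol | Oc1cc(OCc2ccccc2)cc(OCc2ccccc2)c1 | starting material
8 | [3,5-bis(benzyloxy)phenoxy]triisopropylsilane | CC(C)[Si](Oc1cc(OCc2ccccc2)cc(OCc2ccccc2)c1)(C(C)C)C(C)C | intermediate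
9 | 4β-[2,6-bis(benzyloxy)-4-(triisopropylsilyloxy)phenyl]-3-O-Gal(Bn)3-5,7,3',4'-tetra-O-benzylepicatechin | O=C(c5cc(OCc9ccccc9)c(OCc9ccccc9)c(OCc9ccccc9)c5)O[C@@H]1[C@@H](c3c(OCc9ccccc9)cc(O[Si](C(C)C)(C(C)C)C(C)C)cc3OCc9ccccc9)c2c(OCc9ccccc9)cc(OCc9ccccc9)cc2O[C@@H]1c1ccc(OCc9ccccc9)c(OCc9ccccc9)c1 | intermediate
10 | 4β-[2,6-bis(benzyloxy)-4-hydroxyphenyl]-3-O-Gal(Bn)3-5,7,3',4'-tetra-O-benzylepicatechin | O=C(c5cc(OCc9ccccc9)c(OCc9ccccc9)c(OCc9ccccc9)c5)O[C@@H]1[C@@H](c3c(OCc9ccccc9)cc(O)cc3OCc9ccccc9)c2c(OCc9ccccc9)cc(OCc9ccccc9)cc2O[C@@H]1c1ccc(OCc9ccccc9)c(OCc9ccccc9)c1 | intermediate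
11 | salicyl alcohol: 4β-[2,6-bis(benzyloxy)-4-hydroxy-3-(hydroxymethyl)phenyl] analogue of 10 (formed as its magnesium salt) | O=C(c5cc(OCc9ccccc9)c(OCc9ccccc9)c(OCc9ccccc9)c5)O[C@@H]1[C@@H](c3c(OCc9ccccc9)cc(O)c(CO)c3OCc9ccccc9)c2c(OCc9ccccc9)cc(OCc9ccccc9)cc2O[C@@H]1c1ccc(OCc9ccccc9)c(OCc9ccccc9)c1 | intermediate (not isolated)
12 | 4β-[2,6-bis(benzyloxy)-3-formyl-4-hydroxyphenyl]-3-O-Gal(Bn)3-5,7,3',4'-tetra-O-benzylepicatechin | O=C(c5cc(OCc9ccccc9)c(OCc9ccccc9)c(OCc9ccccc9)c5)O[C@@H]1[C@@H](c3c(OCc9ccccc9)cc(O)c(C=O)c3OCc9ccccc9)c2c(OCc9ccccc9)cc(OCc9ccccc9)cc2O[C@@H]1c1ccc(OCc9ccccc9)c(OCc9ccccc9)c1 | intermediate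
13 | 4β-[2,6-bis(benzyloxy)-3-formyl-4-(triisopropylsilyloxy)phenyl]-3-O-Gal(Bn)3-5,7,3',4'-tetra-O-benzylepicatechin | O=C(c5cc(OCc9ccccc9)c(OCc9ccccc9)c(OCc9ccccc9)c5)O[C@@H]1[C@@H](c3c(OCc9ccccc9)cc(O[Si](C(C)C)(C(C)C)C(C)C)c(C=O)c3OCc9ccccc9)c2c(OCc9ccccc9)cc(OCc9ccccc9)cc2O[C@@H]1c1ccc(OCc9ccccc9)c(OCc9ccccc9)c1 | intermediate
14 | 3,4-bis(benzyloxy)benzaldehyde | O=Cc1ccc(OCc2ccccc2)c(OCc2ccccc2)c1 | starting material
15 | 1,2-bis(benzyloxy)-4-ethynylbenzene | C#Cc1ccc(OCc2ccccc2)c(OCc2ccccc2)c1 | intermediate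
16 | lithium [3,4-bis(benzyloxy)phenyl]acetylide | [Li]C#Cc1ccc(OCc2ccccc2)c(OCc2ccccc2)c1 | intermediate (not isolated)
17 | propargylic alcohol on ring D, (1R) carbinol drawn (C4 of unit M), aryl silyl ether | O=C(c5cc(OCc9ccccc9)c(OCc9ccccc9)c(OCc9ccccc9)c5)O[C@@H]1[C@@H](c3c(OCc9ccccc9)cc(O[Si](C(C)C)(C(C)C)C(C)C)c([C@H](O)C#Cc6ccc(OCc9ccccc9)c(OCc9ccccc9)c6)c3OCc9ccccc9)c2c(OCc9ccccc9)cc(OCc9ccccc9)cc2O[C@@H]1c1ccc(OCc9ccccc9)c(OCc9ccccc9)c1 | intermediate
18 | propargylic methyl ether of 17, (1R) drawn | O=C(c5cc(OCc9ccccc9)c(OCc9ccccc9)c(OCc9ccccc9)c5)O[C@@H]1[C@@H](c3c(OCc9ccccc9)cc(O[Si](C(C)C)(C(C)C)C(C)C)c([C@H](OC)C#Cc6ccc(OCc9ccccc9)c(OCc9ccccc9)c6)c3OCc9ccccc9)c2c(OCc9ccccc9)cc(OCc9ccccc9)cc2O[C@@H]1c1ccc(OCc9ccccc9)c(OCc9ccccc9)c1 | intermediate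
19 | (Z)-alkene, (1R,2Z)-1-methoxy-3-aryl-prop-2-enyl chain on ring D, aryl silyl ether | O=C(c5cc(OCc9ccccc9)c(OCc9ccccc9)c(OCc9ccccc9)c5)O[C@@H]1[C@@H](c3c(OCc9ccccc9)cc(O[Si](C(C)C)(C(C)C)C(C)C)c([C@H](OC)/C=C\c6ccc(OCc9ccccc9)c(OCc9ccccc9)c6)c3OCc9ccccc9)c2c(OCc9ccccc9)cc(OCc9ccccc9)cc2O[C@@H]1c1ccc(OCc9ccccc9)c(OCc9ccccc9)c1 | intermediate
20 | (2S,3S)-cis-epoxide (flavan numbering of unit M), C4 methoxy carbon S, aryl silyl ether | O=C(c5cc(OCc9ccccc9)c(OCc9ccccc9)c(OCc9ccccc9)c5)O[C@@H]1[C@@H](c3c(OCc9ccccc9)cc(O[Si](C(C)C)(C(C)C)C(C)C)c([C@H](OC)[C@H]4O[C@H]4c6ccc(OCc9ccccc9)c(OCc9ccccc9)c6)c3OCc9ccccc9)c2c(OCc9ccccc9)cc(OCc9ccccc9)cc2O[C@@H]1c1ccc(OCc9ccccc9)c(OCc9ccccc9)c1 | intermediate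
21 | (2S,3S)-cis-epoxide with free phenol para to unit U (precursor of the key step) | O=C(c5cc(OCc9ccccc9)c(OCc9ccccc9)c(OCc9ccccc9)c5)O[C@@H]1[C@@H](c3c(OCc9ccccc9)cc(O)c([C@H](OC)[C@H]4O[C@H]4c6ccc(OCc9ccccc9)c(OCc9ccccc9)c6)c3OCc9ccccc9)c2c(OCc9ccccc9)cc(OCc9ccccc9)cc2O[C@@H]1c1ccc(OCc9ccccc9)c(OCc9ccccc9)c1 | intermediate
22 | benzylated epicatechin 3-O-gallate-(4β→6)-4β-methoxyepicatechin, unit M (2R,3R,4S) with free 3-hydroxyl (product of the key step) | O=C(c5cc(OCc9ccccc9)c(OCc9ccccc9)c(OCc9ccccc9)c5)O[C@@H]1[C@@H](c3c(OCc9ccccc9)cc4c(c3OCc9ccccc9)[C@H](OC)[C@@H](O)[C@@H](c6ccc(OCc9ccccc9)c(OCc9ccccc9)c6)O4)c2c(OCc9ccccc9)cc(OCc9ccccc9)cc2O[C@@H]1c1ccc(OCc9ccccc9)c(OCc9ccccc9)c1 | intermediate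
23 | benzylated epicatechin 3-O-gallate-(4β→6)-4β-methoxyepicatechin 3-O-gallate | O=C(c5cc(OCc9ccccc9)c(OCc9ccccc9)c(OCc9ccccc9)c5)O[C@@H]1[C@@H](c3c(OCc9ccccc9)cc4c(c3OCc9ccccc9)[C@H](OC)[C@@H](OC(=O)c7cc(OCc9ccccc9)c(OCc9ccccc9)c(OCc9ccccc9)c7)[C@@H](c6ccc(OCc9ccccc9)c(OCc9ccccc9)c6)O4)c2c(OCc9ccccc9)cc(OCc9ccccc9)cc2O[C@@H]1c1ccc(OCc9ccccc9)c(OCc9ccccc9)c1 | intermediate
24 | (+)-catechin | O[C@H]1Cc2c(O)cc(O)cc2O[C@@H]1c1ccc(O)c(O)c1 | starting material
25 | 5,7,3',4'-tetra-O-benzyl-(+)-catechin | O[C@H]1Cc2c(OCc9ccccc9)cc(OCc9ccccc9)cc2O[C@@H]1c1ccc(OCc9ccccc9)c(OCc9ccccc9)c1 | intermediate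
26 | octadeca-O-benzyl derivative of the target | O=C(c5cc(OCc9ccccc9)c(OCc9ccccc9)c(OCc9ccccc9)c5)O[C@@H]1[C@@H](c3c(OCc9ccccc9)cc4c(c3OCc9ccccc9)[C@H](c7c(OCc9ccccc9)cc(OCc9ccccc9)c8c7O[C@H](c6ccc(OCc9ccccc9)c(OCc9ccccc9)c6)[C@@H](O)C8)[C@@H](OC(=O)c7cc(OCc9ccccc9)c(OCc9ccccc9)c(OCc9ccccc9)c7)[C@@H](c6ccc(OCc9ccccc9)c(OCc9ccccc9)c6)O4)c2c(OCc9ccccc9)cc(OCc9ccccc9)cc2O[C@@H]1c1ccc(OCc9ccccc9)c(OCc9ccccc9)c1 | intermediate
27 | CNP0112921.1 | O=C(O[C@@H]1[C@@H](c2c(O)cc3c(c2O)[C@H](c2c(O)cc(O)c4c2O[C@H](c2ccc(O)c(O)c2)[C@@H](O)C4)[C@@H](OC(=O)c2cc(O)c(O)c(O)c2)[C@@H](c2ccc(O)c(O)c2)O3)c2c(O)cc(O)cc2O[C@@H]1c1ccc(O)c(O)c1)c1cc(O)c(O)c(O)c1 | target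

**Step count**

Total: 20 steps. Longest linear sequence: 16 steps (1, 2, 4, 6, 7, 8, 9, 11, 12, 13, 14, 15, 16, 17, 19, 20).

**Steps most likely to fail, with fallbacks**

Step 16 (ring closure). Full ionisation at C2 may outrun the inverting attack, so that the ring drifts to the 2,3-trans isomer. A hydride shift to the benzyl ketone, or ionisation of the C4 methyl ether, may also compete. The fallback reaches the 2,3-cis pattern in two stages and sets out from 19. Iodine-catalysed isomerisation (I2 cat., CH2Cl2, light) should give the (E)-alkene F1. Shi epoxidation with the enantiomer of the fructose-derived ketone (KHSO5, K2CO3 buffer, MeCN/dimethoxymethane, 0 °C), a stereospecific dioxirane oxidation for which (E)-aryl alkenes are the best substrates, should give the (2S,3R)-trans-epoxide F2. Bu4NF/AcOH then frees the phenol of the trans-epoxide F3. Catalytic CSA closes ring C to the 2,3-trans (catechin-type, 2R,3S) flavan-3-ol F4; here inversion and the cation pathway converge on the same isomer. Dess–Martin periodinane gives the flavan-3-one F5. LiBH(s-Bu)3 (THF, −78 °C) delivers hydride trans to the C2 aryl group, the established way of turning a benzylated catechin into an epicatechin, and the route is rejoined at 22. The reduction should be cleanest for the C4 epimer whose methoxy group lies on the face of the C2 aryl group; step 19 accepts either epimer.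

Step 14 (epoxidation). A stepwise oxygen transfer to the electron-rich styrene may allow bond rotation and erode the cis geometry. Facial control may also be weak for the C4 epimer whose allylic bias opposes the catalyst. The fallback moves the control from the catalyst to the C4 centre and sets out from 17 (both epimers). MnO2 (CH2Cl2, rt) gives the ynone F6. Corey–Bakshi–Shibata reduction ((S)-Me-CBS oxazaborolidine, catecholborane, toluene, −78 °C), with the 2,6-disubstituted aryl group as the large and the alkynyl group as the small substituent, should return 17 as the single (R)-carbinol. Steps 12 and 13 then give 19 as one epimer. Dimethyldioxirane (acetone, −40 °C), a concerted and stereospecific oxidant, should add anti to ring D in the conformer of least 1,3-allylic strain, so that C4 alone sets C2 and C3, and the route is rejoined at 20.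

Step 6 (arylation of ring D). Regiocontrol may be lost through attack ortho to the silyloxy group, which would end as a 4→8 link, or through double arylation. The fallback uses a symmetric nucleophile and sets out from 6. Phloroglucinol (5 equiv, TMSOTf, THF/CH2Cl2, −78 to −40 °C) can give only one C-arylation product, the 4β-(2,4,6-trihydroxyphenyl) adduct F7. TIPSCl/imidazole (1 equiv, DMF, 0 °C) silylates the unhindered hydroxyl para to the flavan, giving the para-silyl ether diol F8. BnBr/K2CO3 in acetone benzylates the two flanked phenols and rejoins the route at 9.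

**Further compounds**

F1 | step 16 | (E)-isomer of alkene 19 | O=C(c5cc(OCc9ccccc9)c(OCc9ccccc9)c(OCc9ccccc9)c5)O[C@@H]1[C@@H](c3c(OCc9ccccc9)cc(O[Si](C(C)C)(C(C)C)C(C)C)c([C@H](OC)/C=C/c6ccc(OCc9ccccc9)c(OCc9ccccc9)c6)c3OCc9ccccc9)c2c(OCc9ccccc9)cc(OCc9ccccc9)cc2O[C@@H]1c1ccc(OCc9ccccc9)c(OCc9ccccc9)c1
F2 | step 16 | (2S,3R)-trans-epoxide, aryl silyl ether | O=C(c5cc(OCc9ccccc9)c(OCc9ccccc9)c(OCc9ccccc9)c5)O[C@@H]1[C@@H](c3c(OCc9ccccc9)cc(O[Si](C(C)C)(C(C)C)C(C)C)c([C@H](OC)[C@@H]4O[C@H]4c6ccc(OCc9ccccc9)c(OCc9ccccc9)c6)c3OCc9ccccc9)c2c(OCc9ccccc9)cc(OCc9ccccc9)cc2O[C@@H]1c1ccc(OCc9ccccc9)c(OCc9ccccc9)c1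
F3 | step 16 | (2S,3R)-trans-epoxide with free phenol | O=C(c5cc(OCc9ccccc9)c(OCc9ccccc9)c(OCc9ccccc9)c5)O[C@@H]1[C@@H](c3c(OCc9ccccc9)cc(O)c([C@H](OC)[C@@H]4O[C@H]4c6ccc(OCc9ccccc9)c(OCc9ccccc9)c6)c3OCc9ccccc9)c2c(OCc9ccccc9)cc(OCc9ccccc9)cc2O[C@@H]1c1ccc(OCc9ccccc9)c(OCc9ccccc9)c1
F4 | step 16 | 2,3-trans (2R,3S) flavan-3-ol dimer, 3-epimer of 22 | O=C(c5cc(OCc9ccccc9)c(OCc9ccccc9)c(OCc9ccccc9)c5)O[C@@H]1[C@@H](c3c(OCc9ccccc9)cc4c(c3OCc9ccccc9)[C@H](OC)[C@H](O)[C@@H](c6ccc(OCc9ccccc9)c(OCc9ccccc9)c6)O4)c2c(OCc9ccccc9)cc(OCc9ccccc9)cc2O[C@@H]1c1ccc(OCc9ccccc9)c(OCc9ccccc9)c1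
F5 | step 16 | flavan-3-one of unit M (3-ketone of 22) | O=C(c5cc(OCc9ccccc9)c(OCc9ccccc9)c(OCc9ccccc9)c5)O[C@@H]1[C@@H](c3c(OCc9ccccc9)cc4c(c3OCc9ccccc9)[C@H](OC)C(=O)[C@@H](c6ccc(OCc9ccccc9)c(OCc9ccccc9)c6)O4)c2c(OCc9ccccc9)cc(OCc9ccccc9)cc2O[C@@H]1c1ccc(OCc9ccccc9)c(OCc9ccccc9)c1
F6 | step 14 | ynone from oxidation of 17 | O=C(c5cc(OCc9ccccc9)c(OCc9ccccc9)c(OCc9ccccc9)c5)O[C@@H]1[C@@H](c3c(OCc9ccccc9)cc(O[Si](C(C)C)(C(C)C)C(C)C)c(C(=O)C#Cc6ccc(OCc9ccccc9)c(OCc9ccccc9)c6)c3OCc9ccccc9)c2c(OCc9ccccc9)cc(OCc9ccccc9)cc2O[C@@H]1c1ccc(OCc9ccccc9)c(OCc9ccccc9)c1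
F7 | step 6 | 4β-(2,4,6-trihydroxyphenyl)-3-O-Gal(Bn)3-5,7,3',4'-tetra-O-benzylepicatechin | O=C(c5cc(OCc9ccccc9)c(OCc9ccccc9)c(OCc9ccccc9)c5)O[C@@H]1[C@@H](c3c(O)cc(O)cc3O)c2c(OCc9ccccc9)cc(OCc9ccccc9)cc2O[C@@H]1c1ccc(OCc9ccccc9)c(OCc9ccccc9)c1
F8 | step 6 | 4β-[2,6-dihydroxy-4-(triisopropylsilyloxy)phenyl]-3-O-Gal(Bn)3-5,7,3',4'-tetra-O-benzylepicatechin | O=C(c5cc(OCc9ccccc9)c(OCc9ccccc9)c(OCc9ccccc9)c5)O[C@@H]1[C@@H](c3c(O)cc(O[Si](C(C)C)(C(C)C)C(C)C)cc3O)c2c(OCc9ccccc9)cc(OCc9ccccc9)cc2O[C@@H]1c1ccc(OCc9ccccc9)c(OCc9ccccc9)c1
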